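(The data are simulated from invented constants; scatter was added.)

- West held more Za than Friday's run, 0.25 M against 0.17 M, with the same Zb at 0.50 mM and the same held Ze at 140 mM, so I set the two flasks side by side on one quantity.

| flask | Za | Ze | Zb | remark | time |
|---|---|---|---|---|---|
| Friday's | 0.17 M | 140 mM (held) | 0.50 mM | run made earlier |  |
| west | 0.25 M | 140 mM (held) | 0.50 mM |  | 4.0 h |
| south-east | 0.25 M | 140 mM (held) | 1.0 mM |  | 4.0 h |
| south-west | 0.25 M | 140 mM (held) | 2.0 mM |  | 4.0 h |

Friday's run (percent of the Za charged)

| time / min | Zj / % |
|---|---|
| 12.0 | 6.1 |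
| 25.0 | 20.1 |
| 40.0 | 39.1 |
| 50.0 | 51.9 |
| 60.0 | 65.2 |
| 80.0 | 91.6 |

(each reading ± 0.5 percentage points)

- at the start none of Ze is in solution
- "hardly changes" means that all values lie within two and a half points (for a concentration: within two and a half percent of the largest)
- no earlier run changes the charge of Zb; that part of a forecast is a guess

* [Zj] at the end for west, south-east, south-west, in this order
* how that number moves from the first to the last of them (rises all the way / falls, then rises / rises, then falls / falls all the way / hardly changes)

- Friday's readings rose slowly at first and then lay on a straight line, and from 25.0 min to 80.0 min I read a slope of 2.21 mM min⁻¹ of Zj, with no bend up to the last reading.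
- Drawn back, that line met zero at 9.54 min, a reading with the scatter of the points, and I treated this delay as a small correction to the large term, the charge of Za divided by the slope.
- For west the large term was 113 min, so the sum came to 123 min, and this sum is my finish time, the moment when the delayed straight line reaches the full charge of Za.
- The same sum for Friday's run gave 86.5 min, and its last reading came earlier than that, at 80.0 min, which is why it shows 91.6 % and not a full yield.
- West was given 4.0 h, about twice its finish time, so I reckoned that if the line held beyond Friday's last reading, west would end with Zj equal to its charge of Za.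
- No earlier run changed Zb, so for south-east and south-west I could only guess that more of it would not slow the line.
- The forecast gave 0.25 M, 0.25 M and 0.25 M, with the shape "hardly changes", since it put the end of the reaction “well inside the 4 hours”.

    Zb → 2 Zc (k = 2.51 × 10⁻⁵ s⁻¹)
    Za + Zc → Zh (k = 16500 M⁻¹ s⁻¹)
    Zd + Zh → Zj + Zc (k = 62700 M⁻¹ s⁻¹)
    2 Zh → Zk (k = 1.30 × 10⁸ M⁻¹ s⁻¹)
    Ze ⇌ Zd, rate k5*(csat - [Zd]) (kL = 5.94 × 10⁻⁴ s⁻¹)
    Zd → Zf (k = 2.40 × 10⁻⁷ s⁻¹)
    2 Zd → Zg (k = 6.97 × 10⁻⁴ M⁻¹ s⁻¹)

- The flasks gave 0.250 M, 0.250 M and 0.250 M of Zj, so the row hardly changes. In west, Za, the limiting reagent, stood at 0 % at 4.00 h. At 2.00 h west was still 2.66 min short of its finish time, which on my line means 5.88 mM of Za still to react, and it held 98.5 % of Zj and 3.71 mM of Za. South-east, with twice the Zb, stood ahead of west at that hour, at 99.9 % of Zj.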